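**Retrosynthetic overview**

1. The route rests on the oxane segment C6(–O1)–C1'–C2' (numbering O1, C2 = ring-A carbon, C4 = axial oxygen, C6 = chain carbon). With C2' at the acid level it is a β-oxygenated acid, so it is stored as a β-lactone whose alkyl C6–O bond is displaced by the oxygen of a C2 ring-A aryl ketone.
2. Last bonds: C2'–aryl (ring B) by Negishi coupling of the C2' iodide (from the acid by reduction and iodination) with benzyl-protected 4-bromocatechol, then global hydrogenolysis.
3. The only ring formed is the oxane. O1–C6 is closed by reductive cyclisation of the keto-β-lactone, which sets C6 by inversion and C2 by axial hydride delivery. The β-lactone comes from the C6 aldehyde by a catalytic asymmetric ketene–aldehyde [2+2].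
4. The chain C2–C6 comes from the ring-A dithiane anion plus (R)-epichlorohydrin (C3–C4–C5, C4 stereocentre), then vinyl cuprate, benzylation, dithiane hydrolysis and ozonolysis.

Key step: step 9

**Remarks**

- ArA = 3,4-bis(benzyloxy)-5-methoxyphenyl. Ring locants and descriptors in all names use the numbering O1, C2 (ArA carbon), C4, C6.
- Assumption for step 3: the lithiated dithiane attacks (R)-epichlorohydrin at the epoxide CH2 and not at C–Cl, as is usual for dithiane anions; attack at C–Cl would give the enantiomeric epoxide.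
- Assumption for step 8: the antipode of the aluminium catalyst is chosen to give the 4S lactone; its sense is to be assigned on a simple β-benzyloxy aldehyde before use.

**Route**

Step 1
Reactants: 1 3,4-dihydroxy-5-methoxybenzaldehyde
Product: 2 3,4-bis(benzyloxy)-5-methoxybenzaldehyde
Conditions: BnBr (2.3 equiv), K2CO3, DMF, rt to 60 °C
Reagents that add atoms: benzyl bromide, BrCc1ccccc1
Why: Williamson etherification of both phenols should proceed cleanly, the aldehyde being inert to carbonate.

Step 2
Reactants: 2 3,4-bis(benzyloxy)-5-methoxybenzaldehyde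
Product: 3 2-ArA-1,3-dithiane
Conditions: HS(CH2)3SH (1.1 equiv), BF3·OEt2 (0.2 equiv), CH2Cl2, 0 °C to rt
Reagents that add atoms: propane-1,3-dithiol, SCCCS
Why: Lewis-acid-catalysed dithioacetalisation of an aryl aldehyde is fast at 0 °C, well below the conditions needed to cleave benzyl ethers, and provides the Corey–Seebach acyl-anion equivalent.

Step 3
Reactants: 3 2-ArA-1,3-dithiane; 4 (R)-epichlorohydrin
Product: 7 2-ArA-2-{[(2R)-oxiran-2-yl]methyl}-1,3-dithiane, via 2-lithio-1,3-dithiane 5 (not isolated), via lithium chlorohydrin alkoxide 6 (not isolated)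
Conditions: n-BuLi (1.05 equiv), THF, −78 to −30 °C; then 4 (1.2 equiv), −78 °C to rt
Reagents that add atoms: none
Why: Corey–Seebach alkylation in which the benzylic dithiane anion opens the epoxide at its CH2 and the resulting alkoxide closes onto the CH2Cl carbon on warming (intramolecular Williamson), so the epichlorohydrin stereocentre is never touched and becomes C4.

Step 4
Reactants: 7 2-ArA-2-{[(2R)-oxiran-2-yl]methyl}-1,3-dithiane
Product: 8 (2S)-1-(2-ArA-1,3-dithian-2-yl)pent-4-en-2-ol
Conditions: CH2=CHMgBr (2.5 equiv), CuI (15 mol %), THF, −40 to −20 °C; aq. NH4Cl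
Reagents that add atoms: vinylmagnesium bromide, C=C[Mg]Br
Why: Copper-catalysed Grignard opening of a terminal epoxide occurs at the unsubstituted carbon (C5), leaving the C4 carbinol configuration intact.

Step 5
Reactants: 8 (2S)-1-(2-ArA-1,3-dithian-2-yl)pent-4-en-2-ol
Product: 9 2-ArA-2-[(2S)-2-(benzyloxy)pent-4-en-1-yl]-1,3-dithiane
Conditions: NaH (1.5 equiv), BnBr (1.3 equiv), Bu4NI (cat.), THF/DMF, 0 °C to rt
Reagents that add atoms: benzyl bromide, BrCc1ccccc1
Why: Williamson benzylation of the secondary alkoxide; nothing else in the molecule is base-sensitive while the ketone is still masked.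

Step 6
Reactants: 9 2-ArA-2-[(2S)-2-(benzyloxy)pent-4-en-1-yl]-1,3-dithiane
Product: 10 (3S)-3-(benzyloxy)-1-ArA-hex-5-en-1-one
Conditions: MeI (10 equiv), CaCO3 (5 equiv), MeCN/H2O 4:1, 45 °C
Reagents that add atoms: water, O
Why: Alkylative dithiane hydrolysis (S-methylation, then hydrolysis of the thionium ion) runs at near-neutral pH, which spares the alkene and the benzyl ethers and avoids E1cB loss of the β-benzyloxy group.

Step 7
Reactants: 10 (3S)-3-(benzyloxy)-1-ArA-hex-5-en-1-one
Product: 12 (3S)-3-(benzyloxy)-5-ArA-5-oxopentanal, via secondary ozonide 11 (not isolated)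
Conditions: O3, CH2Cl2, −78 °C, Sudan Red 7B as end-point indicator; then PPh3, −78 °C to rt; used crude
Reagents that add atoms: ozone, [O-][O+]=O
Why: Ozonolysis with reductive work-up cleaves the terminal alkene much faster than ozone attacks the alkoxyarenes or benzyl ethers, and the indicator dye stops the addition at the end-point.

Step 8
Reactants: 12 (3S)-3-(benzyloxy)-5-ArA-5-oxopentanal; 13 acetyl bromide
Product: 14 (4S)-4-[(2S)-2-(benzyloxy)-4-ArA-4-oxobutyl]oxetan-2-one
Conditions: AcBr (2 equiv), i-Pr2NEt (1.7 equiv), Al(III)–triamine bis(triflamide) catalyst (valinol-derived, 10–15 mol %), CH2Cl2, −50 °C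
Reagents that add atoms: none
Why: Catalytic asymmetric acyl halide–aldehyde cyclocondensation (formal ketene–aldehyde [2+2]), for which β-benzyloxy aldehydes are established substrates, should engage only the aldehyde (the aryl ketone is inert to ketene at −50 °C) and set the lactone carbon S under catalyst control, reinforced by the polar 1,3-anti preference of β-alkoxy aldehydes.

Step 9
Reactants: 14 (4S)-4-[(2S)-2-(benzyloxy)-4-ArA-4-oxobutyl]oxetan-2-one
Product: 17 [(2S,4S,6R)-4-(benzyloxy)-2-ArA-oxan-6-yl]acetic acid, via oxocarbenium triflate 15 (not isolated), via triethylsilyl ester 16 (not isolated)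
Conditions: Et3SiH (5 equiv), TESOTf (1.2 equiv), CH2Cl2, −78 to −40 °C; pH 7 buffer, then aqueous work-up
Reagents that add atoms: none
Why: TESOTf activates the β-lactone carbonyl and the Lewis-basic oxygen of the electron-rich aryl ketone displaces the lactone alkyl C6–O bond from the rear, which releases the four-ring strain, frees the acid as its silyl ester and closes the oxane as the ring-A-stabilised 2-aryl oxocarbenium ion 15, which Et3SiH then reduces; the closest known reaction type is the Mead reductive cyclisation of keto-β-lactones to cis-2,5-oxolanes and cis-2,6-oxanes with invertive alkyl C–O cleavage. The one ring formed, the oxane, is closed at O1–C6 in the 6-exo-tet mode. C6 is set stereospecifically by SN2 inversion of the catalyst-defined (S)-lactone carbon, which places the acetic acid arm on the face opposite to the C4 benzyloxy group. C2 is set by axial hydride delivery to the half-chair that holds the C6 arm pseudoequatorial and the C4 benzyloxy group pseudoaxial (its electrostatically preferred position, and no obstacle to a nucleophile as small as hydride), so ring A ends equatorial and cis to the C6 arm. The step needs alkyl-oxygen rather than acyl-oxygen cleavage and cyclisation ahead of direct ketone reduction; the first is secured by the lactone strain and the absence of any external nucleophile, the second by the intramolecular six-membered arrangement and by holding the mixture cold with a limited excess of silane, which also protects the benzylic C2–O1 bond of 16 from a second ionic reduction.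

Step 10
Reactants: 17 [(2S,4S,6R)-4-(benzyloxy)-2-ArA-oxan-6-yl]acetic acid
Product: 18 2-[(2S,4S,6S)-4-(benzyloxy)-2-ArA-oxan-6-yl]ethan-1-ol
Conditions: BH3·THF (2.5 equiv), THF, 0 °C to rt; MeOH quench
Reagents that add atoms: none
Why: Borane reduces the carboxylic acid chemoselectively through its acyloxyborane, leaving the benzyl and cyclic ethers and all three stereocentres untouched.

Step 11
Reactants: 18 2-[(2S,4S,6S)-4-(benzyloxy)-2-ArA-oxan-6-yl]ethan-1-ol
Product: 19 (2S,4S,6R)-4-(benzyloxy)-2-ArA-6-(2-iodoethyl)oxane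
Conditions: I2 (1.3 equiv), PPh3 (1.3 equiv), imidazole (2 equiv), CH2Cl2, 0 °C to rt
Reagents that add atoms: iodine, II
Why: Appel-type (Garegg–Samuelsson) iodination converts the primary alcohol by SN2 displacement of the alkoxyphosphonium ion; the C6 descriptor changes only through CIP priorities.

Step 12
Reactants: 20 4-bromocatechol
Product: 21 4-bromo-1,2-bis(benzyloxy)benzene
Conditions: BnBr (2.3 equiv), K2CO3, DMF, 60 °C
Reagents that add atoms: benzyl bromide, BrCc1ccccc1
Why: Williamson etherification of both catechol hydroxyls gives the ring-B coupling partner in the same protecting group as the rest of the molecule.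

Step 13
Reactants: 19 (2S,4S,6R)-4-(benzyloxy)-2-ArA-6-(2-iodoethyl)oxane; 21 4-bromo-1,2-bis(benzyloxy)benzene
Product: 23 (2S,4S,6S)-4-(benzyloxy)-2-ArA-6-{2-[3,4-bis(benzyloxy)phenyl]ethyl}oxane, via alkylzinc iodide 22 (not isolated)
Conditions: Zn dust (activated with BrCH2CH2Br and TMSCl), LiCl, THF, 40 °C; then 21 (1.5 equiv), Pd(OAc)2 (2 mol %), SPhos (4 mol %), THF, rt to 50 °C
Reagents that add atoms: none
Why: Zinc insertion into the primary iodide followed by Negishi sp3–sp2 coupling is reliable for electron-rich aryl bromides with a biaryl phosphine ligand; the γ-alkoxy alkylzinc reagent has no β-leaving group and no stereocentre is involved.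

Step 14
Reactants: 23 (2S,4S,6S)-4-(benzyloxy)-2-ArA-6-{2-[3,4-bis(benzyloxy)phenyl]ethyl}oxane
Product: 24 5-[(2S,4S,6S)-6-[2-(3,4-dihydroxyphenyl)ethyl]-4-hydroxyoxan-2-yl]-3-methoxybenzene-1,2-diol
Conditions: H2 (1 atm), 10% Pd/C, EtOAc/MeOH, rt, monitored and stopped at full debenzylation; degassed solvents
Reagents that add atoms: none
Why: Catalytic hydrogenolysis should remove the four aryl benzyl ethers quickly and the secondary alkyl benzyl ether more slowly, while the ring C2–O1 bond, a more hindered dialkyl benzylic ether, should survive under neutral conditions at 1 atm.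

**Compound list**

1 | 3,4-dihydroxy-5-methoxybenzaldehyde | COc1cc(C=O)cc(O)c1O | starting material
2 | 3,4-bis(benzyloxy)-5-methoxybenzaldehyde | COc1cc(C=O)cc(OCc2ccccc2)c1OCc1ccccc1 | intermediate
3 | 2-ArA-1,3-dithiane | COc1cc(C2SCCCS2)cc(OCc2ccccc2)c1OCc1ccccc1 | intermediate
4 | (R)-epichlorohydrin | ClC[C@H]1CO1 | starting material
5 | 2-ArA-2-lithio-1,3-dithiane | COc1cc(C2([Li])SCCCS2)cc(OCc2ccccc2)c1OCc1ccccc1 | intermediate
6 | lithium (2R)-1-chloro-3-(2-ArA-1,3-dithian-2-yl)propan-2-olate | COc1cc(C2(C[C@@H](O[Li])CCl)SCCCS2)cc(OCc2ccccc2)c1OCc1ccccc1 | intermediate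
7 | 2-ArA-2-{[(2R)-oxiran-2-yl]methyl}-1,3-dithiane | COc1cc(C2(C[C@@H]3CO3)SCCCS2)cc(OCc2ccccc2)c1OCc1ccccc1 | intermediate
8 | (2S)-1-(2-ArA-1,3-dithian-2-yl)pent-4-en-2-ol | COc1cc(C2(C[C@@H](O)CC=C)SCCCS2)cc(OCc2ccccc2)c1OCc1ccccc1 | intermediate
9 | 2-ArA-2-[(2S)-2-(benzyloxy)pent-4-en-1-yl]-1,3-dithiane | COc1cc(C2(C[C@@H](OCc3ccccc3)CC=C)SCCCS2)cc(OCc2ccccc2)c1OCc1ccccc1 | intermediate
10 | (3S)-3-(benzyloxy)-1-ArA-hex-5-en-1-one | COc1cc(C(=O)C[C@@H](OCc2ccccc2)CC=C)cc(OCc2ccccc2)c1OCc1ccccc1 | intermediate
11 | secondary ozonide (1,2,4-trioxolane) of 10 | COc1cc(C(=O)C[C@@H](OCc2ccccc2)CC2OCOO2)cc(OCc2ccccc2)c1OCc1ccccc1 | intermediate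
12 | (3S)-3-(benzyloxy)-5-ArA-5-oxopentanal | COc1cc(C(=O)C[C@@H](OCc2ccccc2)CC=O)cc(OCc2ccccc2)c1OCc1ccccc1 | intermediate
13 | acetyl bromide | CC(=O)Br | starting material
14 | (4S)-4-[(2S)-2-(benzyloxy)-4-ArA-4-oxobutyl]oxetan-2-one | COc1cc(C(=O)C[C@@H](OCc2ccccc2)C[C@H]2CC(=O)O2)cc(OCc2ccccc2)c1OCc1ccccc1 | intermediate
15 | 2-ArA oxocarbenium triflate of the oxane, C6 arm as triethylsilyl ester | COc1cc(C2=[O+][C@@H](CC(=O)O[Si](CC)(CC)CC)C[C@H](OCc3ccccc3)C2)cc(OCc2ccccc2)c1OCc1ccccc1.[O-]S(=O)(=O)C(F)(F)F | intermediate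
16 | triethylsilyl [(2S,4S,6R)-4-(benzyloxy)-2-ArA-oxan-6-yl]acetate | COc1cc([C@@H]2C[C@@H](OCc3ccccc3)C[C@H](CC(=O)O[Si](CC)(CC)CC)O2)cc(OCc2ccccc2)c1OCc1ccccc1 | intermediate
17 | [(2S,4S,6R)-4-(benzyloxy)-2-ArA-oxan-6-yl]acetic acid | COc1cc([C@@H]2C[C@@H](OCc3ccccc3)C[C@H](CC(=O)O)O2)cc(OCc2ccccc2)c1OCc1ccccc1 | intermediate
18 | 2-[(2S,4S,6S)-4-(benzyloxy)-2-ArA-oxan-6-yl]ethan-1-ol | COc1cc([C@@H]2C[C@@H](OCc3ccccc3)C[C@H](CCO)O2)cc(OCc2ccccc2)c1OCc1ccccc1 | intermediate
19 | (2S,4S,6R)-4-(benzyloxy)-2-ArA-6-(2-iodoethyl)oxane | COc1cc([C@@H]2C[C@@H](OCc3ccccc3)C[C@H](CCI)O2)cc(OCc2ccccc2)c1OCc1ccccc1 | intermediate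
20 | 4-bromocatechol | Oc1ccc(Br)cc1O | starting material
21 | 4-bromo-1,2-bis(benzyloxy)benzene | Brc1ccc(OCc2ccccc2)c(OCc2ccccc2)c1 | intermediate
22 | {2-[(2S,4S,6R)-4-(benzyloxy)-2-ArA-oxan-6-yl]ethyl}zinc iodide | COc1cc([C@@H]2C[C@@H](OCc3ccccc3)C[C@H](CC[Zn]I)O2)cc(OCc2ccccc2)c1OCc1ccccc1 | intermediate
23 | (2S,4S,6S)-4-(benzyloxy)-2-ArA-6-{2-[3,4-bis(benzyloxy)phenyl]ethyl}oxane | COc1cc([C@@H]2C[C@@H](OCc3ccccc3)C[C@H](CCc3ccc(OCc4ccccc4)c(OCc4ccccc4)c3)O2)cc(OCc2ccccc2)c1OCc1ccccc1 | intermediate
24 | 5-[(2S,4S,6S)-6-[2-(3,4-dihydroxyphenyl)ethyl]-4-hydroxyoxan-2-yl]-3-methoxybenzene-1,2-diol | COc1cc([C@@H]2C[C@@H](O)C[C@H](CCc3ccc(O)c(O)c3)O2)cc(O)c1O | target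

**Step count**

Total: 14 steps. Longest linear sequence: 13 steps (steps 1–11, 13 and 14, from 3,4-dihydroxy-5-methoxybenzaldehyde); step 12 is a one-step branch.

**Steps most likely to fail**

1. Step 9 (key step). The aryl ketone may be reduced by the silane before it attacks the lactone, which would lose control at C2. The benzylic C2–O1 bond of the product may ionise and be reduced a second time. The C4 benzyloxy group may be lost by elimination from the oxocarbenium ion. Fallback, setting out from aldehyde 12 and returning at alcohol 18: the ring would be closed by reductive etherification of a δ-hydroxy ketone, which keeps the C6 oxygen and therefore needs the 4,6-syn carbinol. Aldehyde 12 would be allylated chemoselectively with (−)-B-allyldiisopinocampheylborane (Brown allylation, Et2O, −100 to −78 °C, ethanolamine work-up; this antipode is expected to give the 5S carbinol under reagent control against the substrate's 1,3-anti bias) to give (3S,5S)-3-(benzyloxy)-1-ArA-5-hydroxyoct-7-en-1-one F1. Et3SiH with BF3·OEt2 in CH2Cl2/MeCN at −78 to −40 °C should then reduce its hemiketal through the same 2-aryl oxocarbenium ion with axial hydride delivery to (2S,4S,6S)-4-(benzyloxy)-2-ArA-6-(prop-2-en-1-yl)oxane F2. Ozonolysis of F2 with NaBH4 work-up gives alcohol 18.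

2. Step 8. The keto-aldehyde carries a benzyloxy group β to both carbonyls and may lose benzyl alcohol under the amine base, and the catalyst may give insufficient facial selectivity on this substrate. Fallback, setting out from aldehyde 12 and returning at β-lactone 14: a substrate-controlled Mukaiyama aldol addition of 1-(tert-butylsulfanyl)-1-(trimethylsilyloxy)ethene with BF3·OEt2 in CH2Cl2 at −78 °C (open transition state, 1,3-anti induction by the β-benzyloxy group, no amine present) would give S-tert-butyl (3S,5S)-5-(benzyloxy)-7-ArA-3-hydroxy-7-oxoheptanethioate F3. Silver(I) trifluoroacetate in wet THF would hydrolyse the thioester to (3S,5S)-5-(benzyloxy)-7-ArA-3-hydroxy-7-oxoheptanoic acid F4. PhSO2Cl in pyridine at 0 °C would lactonise F4 by carboxyl activation, with retention at the carbinol carbon, to give 14.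

3. Step 14. Hydrogenolysis may also cleave the benzylic C2–O1 ring bond next to the electron-rich ring A, or may stall at the secondary alkyl benzyl ether; the polyphenol product is also prone to air oxidation. Fallback, setting out from 23 and arriving directly at 24: non-reductive Lewis-acid debenzylation with BCl3 and pentamethylbenzene as benzyl-cation scavenger in CH2Cl2 at −78 °C, which removes aryl and alkyl benzyl ethers and leaves the aryl methyl ether; it makes no new compound.

**Further compounds**

F1 | step 9 | (3S,5S)-3-(benzyloxy)-1-ArA-5-hydroxyoct-7-en-1-one | COc1cc(C(=O)C[C@@H](OCc2ccccc2)C[C@H](CC=C)O)cc(OCc2ccccc2)c1OCc1ccccc1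
F2 | step 9 | (2S,4S,6S)-4-(benzyloxy)-2-ArA-6-(prop-2-en-1-yl)oxane | COc1cc([C@@H]2C[C@@H](OCc3ccccc3)C[C@H](CC=C)O2)cc(OCc2ccccc2)c1OCc1ccccc1
F3 | step 8 | S-tert-butyl (3S,5S)-5-(benzyloxy)-7-ArA-3-hydroxy-7-oxoheptanethioate | COc1cc(C(=O)C[C@@H](OCc2ccccc2)C[C@H](O)CC(=O)SC(C)(C)C)cc(OCc2ccccc2)c1OCc1ccccc1
F4 | step 8 | (3S,5S)-5-(benzyloxy)-7-ArA-3-hydroxy-7-oxoheptanoic acid | COc1cc(C(=O)C[C@@H](OCc2ccccc2)C[C@H](O)CC(=O)O)cc(OCc2ccccc2)c1OCc1ccccc1
F0 | step 14 | none | none
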